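**Retrosynthetic overview**

1. The target is unmasked last: hydrolysis of a dioxolane (the masked 5-acetyl group) and, before that, angeloylation of the C3 hydroxyl of the cis-(2R,3R)-2-isopropenyl-2,3-dihydrobenzofuran-3-ol 19.
2. The strategy rests on the dihydrofuran ring (O1, C2, C3, C3a, C7a): benzylic C3 carries oxygen and its neighbour C2 carries O1 and an isopropenyl group. This Ar–CH(O)–CH(OAr)–C(CH3)=CH2 homoallylic alcohol is what a [2,3]-Wittig shift gives from a benzyl 2-methylallyl ether whose far allyl carbon is an enol ether bound through O1 to the same benzene ring.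
3. Key disconnection: C2–C3. Tying the C3 oxygen to the isopropenyl CH2 gives the eight-membered (2Z)-4H,6H-1,5-benzodioxocine 16, which a chiral lithium base contracts to the five-membered ring.
4. Ring 16 is opened at the benzylic C–O bond (desilylative Williamson closure) and at the aryl O–vinyl bond (copper-catalysed coupling with a Z-vinyl iodide made from propargyl alcohol).
5. The arene comes from 2,3-dimethoxyphenol by ortho-formylation, para-bromination and Stille coupling/ketal exchange. Ring order: benzene (given), eight-membered dioxocine (step 9), dihydrofuran (step 10, with loss of the eight-membered ring).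

Key step: step 10

Assumption: the sense of induction of the bis(oxazoline) ligand on this new substrate cannot be derived from precedent; the (S,S)-ligand is written, and its (R,R)-enantiomer is to be used if the (2S,3S) alcohol should predominate.

**Route**

Step 1
Reactants: 1 2,3-dimethoxyphenol
Product: 2 2-hydroxy-3,4-dimethoxybenzaldehyde
Conditions: MgCl2, Et3N, (CH2O)n, MeCN, reflux; aq. HCl work-up
Reagents that add atoms: paraformaldehyde (formaldehyde), C=O
Why: Casnati–Skattebøl ortho-formylation through the magnesium phenoxide can only reach C6, the single free position ortho to the hydroxyl, so one regioisomer is expected.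

Step 2
Reactants: 2 2-hydroxy-3,4-dimethoxybenzaldehyde
Product: 3 5-bromo-2-hydroxy-3,4-dimethoxybenzaldehyde
Conditions: Br2, NaOAc, AcOH, rt
Reagents that add atoms: bromine, BrBr
Why: Electrophilic aromatic bromination should take the one position para to the hydroxyl (C5, also ortho to a methoxy and meta to the formyl group), which fixes the site of the later acetyl group without the regiochemical doubt of a Fries or Friedel–Crafts acylation.

Step 3
Reactants: 3 5-bromo-2-hydroxy-3,4-dimethoxybenzaldehyde; 4 tributyl(1-ethoxyvinyl)stannane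
Product: 6 2-hydroxy-3,4-dimethoxy-5-(2-methyl-1,3-dioxolan-2-yl)benzaldehyde, via α-ethoxyvinyl arene 5 (not isolated)
Conditions: Pd(PPh3)4 (5 mol%), toluene, 100 °C; then HOCH2CH2OH (1.5 equiv), PPTS (cat.), rt; aq. KF work-up
Reagents that add atoms: ethylene glycol, OCCO
Why: Stille coupling with the α-ethoxyvinyl stannane tolerates the free phenol and aldehyde, and the α-aryl enol ether 5 then undergoes fast acid-catalysed acetal exchange with the diol to the dioxolane, whereas the hydrogen-bonded, electron-rich salicylaldehyde should not acetalise with a near-stoichiometric amount of glycol and no water removal.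

Step 4
Reactants: 7 prop-2-yn-1-ol
Product: 9 (2Z)-3-iodo-2-methylprop-2-en-1-ol, via alkenylmagnesium chelate 8 (not isolated)
Conditions: MeMgBr (2.5 equiv), CuI (10 mol%), THF/Et2O, −10 °C to rt; then I2, −10 °C
Reagents that add atoms: methylmagnesium bromide, C[Mg]Br; iodine, II
Why: Copper-catalysed anti-carbomagnesiation of the propargylic alkoxide delivers methyl to C2 and magnesium to C3 inside a five-membered chelate, and iodinolysis with retention should give the Z-iodide in which iodine and CH2OH are cis.

Step 5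
Reactants: 9 (2Z)-3-iodo-2-methylprop-2-en-1-ol
Product: 10 tert-butyl{[(2Z)-3-iodo-2-methylprop-2-en-1-yl]oxy}dimethylsilane
Conditions: TBSCl, imidazole, CH2Cl2, rt
Reagents that add atoms: tert-butyldimethylsilyl chloride, CC(C)(C)[Si](C)(C)Cl
Why: Standard silylation of a primary alcohol masks the hydroxyl so that only the phenol couples in step 6 and only the benzylic hydroxyl is activated in step 8.

Step 6
Reactants: 6 2-hydroxy-3,4-dimethoxy-5-(2-methyl-1,3-dioxolan-2-yl)benzaldehyde; 10 tert-butyl{[(2Z)-3-iodo-2-methylprop-2-en-1-yl]oxy}dimethylsilane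
Product: 11 2-{[(1Z)-3-{[tert-butyl(dimethyl)silyl]oxy}-2-methylprop-1-en-1-yl]oxy}-3,4-dimethoxy-5-(2-methyl-1,3-dioxolan-2-yl)benzaldehyde
Conditions: CuI (10 mol%), N,N-dimethylglycine hydrochloride (30 mol%), Cs2CO3, 1,4-dioxane, 90 °C
Reagents that add atoms: none
Why: Ullmann-type copper-catalysed C–O coupling of a phenoxide with a vinyl iodide proceeds with retention of alkene geometry, so the Z enol ether needed for the ring is fixed here, and ketal, aldehyde and silyl ether are stable to carbonate base.

Step 7
Reactants: 11 the aldehyde of step 6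
Product: 12 [2-{[(1Z)-3-{[tert-butyl(dimethyl)silyl]oxy}-2-methylprop-1-en-1-yl]oxy}-3,4-dimethoxy-5-(2-methyl-1,3-dioxolan-2-yl)phenyl]methanol
Conditions: NaBH4, MeOH, 0 °C
Reagents that add atoms: none
Why: Borohydride reduction of the aryl aldehyde is chemoselective; enol ether, ketal and silyl ether are inert.

Step 8
Reactants: 12 the benzylic alcohol of step 7
Product: 14 tert-butyl{[(2Z)-3-[6-(chloromethyl)-2,3-dimethoxy-4-(2-methyl-1,3-dioxolan-2-yl)phenoxy]-2-methylprop-2-en-1-yl]oxy}dimethylsilane, via benzylic mesylate 13 (not isolated)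
Conditions: MsCl, Et3N, CH2Cl2, 0 °C to rt; crude product used at once
Reagents that add atoms: methanesulfonyl chloride, CS(=O)(=O)Cl
Why: Sulfonylation of the electron-rich benzylic alcohol followed by in situ substitution of the mesylate by the chloride released from MsCl gives the benzylic chloride under amine-buffered conditions that spare the ketal, the enol ether and the silyl ether.

Step 9
Reactants: 14 the benzylic chloride of step 8
Product: 16 (2Z)-9,10-dimethoxy-3-methyl-8-(2-methyl-1,3-dioxolan-2-yl)-4H,6H-1,5-benzodioxocine, via tetrabutylammonium alkoxide 15 (not isolated)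
Conditions: TBAF (1 M in THF, dried over 4 Å sieves), THF (0.005 M), 0 °C to rt
Reagents that add atoms: none
Why: Fluoride desilylation frees an ammonium alkoxide that closes the eight-membered ring by intramolecular Williamson etherification (8-exo-tet) at the activated benzylic chloride, the arene and the Z enol ether holding four ring atoms in a cis arrangement and high dilution suppressing intermolecular reaction.

Step 10
Reactants: 16 (2Z)-9,10-dimethoxy-3-methyl-8-(2-methyl-1,3-dioxolan-2-yl)-4H,6H-1,5-benzodioxocine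
Product: 19 (2R,3R)-6,7-dimethoxy-5-(2-methyl-1,3-dioxolan-2-yl)-2-(prop-1-en-2-yl)-2,3-dihydro-1-benzofuran-3-ol, via benzylic lithium species 17 (not isolated), via lithium alkoxide 18 (not isolated)
Conditions: s-BuLi (1.3 equiv), (S,S)-i-Pr-BOX [2,2-bis((4S)-4-isopropyl-2-oxazolin-2-yl)propane] (1.4 equiv), toluene/hexane, −78 °C; aq. NH4Cl, −78 °C
Reagents that add atoms: none
Why: Proposed new method: the ligand-bound s-BuLi removes one hydrogen of the benzylic OCH2 group (C6 of 16) to give the α-oxybenzyllithium 17, whose carbanion carbon bonds across the ring to the enol-ether carbon C2 in a concerted five-centre, six-electron [2,3]-Wittig shift while the O5–C4 bond breaks and the ring alkene moves to C3=C4 and becomes the isopropenyl group; the closest known reactions are ring-contracting [2,3]-Wittig rearrangements of cyclic allyl ethers and enantioselective [2,3]-Wittig rearrangements of benzyl allyl ethers with alkyllithium/bis(oxazoline) bases, the new element being an enol-ether terminus inside a medium ring. The dihydrofuran ring closes by transannular C–C bond formation, formally a 5-exo-trig attack of the benzylic carbanion on the enol-ether carbon, at the same moment as the eight-membered ring opens. C2 and C3 are set together: the five-membered transition-state array and the new dihydrofuran ring are fused along the bond being made and such a bicyclic array can only be cis-fused, so the C3 oxygen and the isopropenyl carbon must end up on the same face (cis, 2R,3R or 2S,3S). The absolute sense comes from the chiral bis(oxazoline) on lithium, either by choice of one enantiotopic benzylic hydrogen or, if the benzylic lithium epimerises, by faster rearrangement of one ligand-bound diastereomer. The step needs benzylic lithiation in preference to allylic, vinylic or aryl lithiation and a [2,3] in preference to a [1,2] shift: the benzylic site alone gives an aryl-stabilised α-oxy carbanion (an anion at the allylic OCH2 would be destabilised by the donor enol ether and the only aryl hydrogen is flanked on both sides), the ring holds the two reacting carbons within bonding distance, and −78 °C favours the concerted path over radical-pair migration; the dioxolane keeps the acetyl carbon inert to the base.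

Step 11
Reactants: 19 (2R,3R)-6,7-dimethoxy-5-(2-methyl-1,3-dioxolan-2-yl)-2-(prop-1-en-2-yl)-2,3-dihydro-1-benzofuran-3-ol; 20 angelic acid
Product: 23 (2R,3R)-6,7-dimethoxy-5-(2-methyl-1,3-dioxolan-2-yl)-2-(prop-1-en-2-yl)-2,3-dihydro-1-benzofuran-3-yl (2Z)-2-methylbut-2-enoate, via mixed anhydride 21 (not isolated), via sodium alkoxide 22 (not isolated)
Conditions: 20, 2,4,6-trichlorobenzoyl chloride, Et3N, toluene, rt; added to 19/NaN(SiMe3)2 (1.05 equiv), THF, −78 °C to 0 °C; aq. NH4Cl
Reagents that add atoms: none
Why: Yamaguchi-type mixed-anhydride acylation of the sodium alkoxide, preformed from the isolated alcohol with the silazide base, attacks the unhindered angeloyl carbonyl at low temperature without a nucleophilic amine catalyst, the condition known to avoid conjugate-addition-mediated Z to E isomerisation, and it is run before unmasking because the free methyl ketone would be enolised by the base; C2 and C3 are untouched.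

Step 12
Reactants: 23 the angelate ketal of step 11
Product: 24 (2R,3R)-5-acetyl-6,7-dimethoxy-2-(prop-1-en-2-yl)-2,3-dihydro-1-benzofuran-3-yl (2Z)-2-methylbut-2-enoate (CNP0113631.1)
Conditions: PPTS (cat.), THF/H2O (4:1), rt
Reagents that add atoms: water, O
Why: Acid-catalysed ketal hydrolysis is very fast for this dioxolane because its oxocarbenium ion is stabilised by the ortho methoxy group and the para ring oxygen, so buffered conditions that leave the benzylic angelate, the isopropenyl group and both stereocenters alone should suffice.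

**Compound list**

1 | 2,3-dimethoxyphenol | COc1cccc(O)c1OC | starting material
2 | 2-hydroxy-3,4-dimethoxybenzaldehyde | COc1ccc(C=O)c(O)c1OC | intermediate
3 | 5-bromo-2-hydroxy-3,4-dimethoxybenzaldehyde | COc1c(Br)cc(C=O)c(O)c1OC | intermediate
4 | tributyl(1-ethoxyvinyl)stannane | CCCC[Sn](CCCC)(CCCC)C(=C)OCC | starting material
5 | 5-(1-ethoxyvinyl)-2-hydroxy-3,4-dimethoxybenzaldehyde | CCOC(=C)c1cc(C=O)c(O)c(OC)c1OC | intermediate (not isolated)
6 | 2-hydroxy-3,4-dimethoxy-5-(2-methyl-1,3-dioxolan-2-yl)benzaldehyde | CC1(OCCO1)c1cc(C=O)c(O)c(OC)c1OC | intermediate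
7 | prop-2-yn-1-ol | C#CCO | starting material
8 | 4-methyl-2,5-dihydro-1,2-oxamagnesole (cyclic Z-alkenylmagnesium alkoxide) | CC1=C[Mg]OC1 | intermediate (not isolated)
9 | (2Z)-3-iodo-2-methylprop-2-en-1-ol | OC/C(C)=C\I | intermediate
10 | tert-butyl{[(2Z)-3-iodo-2-methylprop-2-en-1-yl]oxy}dimethylsilane | CC(C)(C)[Si](C)(C)OC/C(C)=C\I | intermediate
11 | 2-{[(1Z)-3-{[tert-butyl(dimethyl)silyl]oxy}-2-methylprop-1-en-1-yl]oxy}-3,4-dimethoxy-5-(2-methyl-1,3-dioxolan-2-yl)benzaldehyde | CC1(OCCO1)c1cc(C=O)c(O/C=C(C)\CO[Si](C)(C)C(C)(C)C)c(OC)c1OC | intermediate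
12 | [2-{[(1Z)-3-{[tert-butyl(dimethyl)silyl]oxy}-2-methylprop-1-en-1-yl]oxy}-3,4-dimethoxy-5-(2-methyl-1,3-dioxolan-2-yl)phenyl]methanol | CC1(OCCO1)c1cc(CO)c(O/C=C(C)\CO[Si](C)(C)C(C)(C)C)c(OC)c1OC | intermediate
13 | methanesulfonate of 12 | CC1(OCCO1)c1cc(COS(C)(=O)=O)c(O/C=C(C)\CO[Si](C)(C)C(C)(C)C)c(OC)c1OC | intermediate (not isolated)
14 | tert-butyl{[(2Z)-3-[6-(chloromethyl)-2,3-dimethoxy-4-(2-methyl-1,3-dioxolan-2-yl)phenoxy]-2-methylprop-2-en-1-yl]oxy}dimethylsilane | CC1(OCCO1)c1cc(CCl)c(O/C=C(C)\CO[Si](C)(C)C(C)(C)C)c(OC)c1OC | intermediate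
15 | tetrabutylammonium (2Z)-3-[6-(chloromethyl)-2,3-dimethoxy-4-(2-methyl-1,3-dioxolan-2-yl)phenoxy]-2-methylprop-2-en-1-olate | CC1(OCCO1)c1cc(CCl)c(O/C=C(C)\C[O-])c(OC)c1OC.CCCC[N+](CCCC)(CCCC)CCCC | intermediate (not isolated)
16 | (2Z)-9,10-dimethoxy-3-methyl-8-(2-methyl-1,3-dioxolan-2-yl)-4H,6H-1,5-benzodioxocine | C/C1=C/Oc2c(cc(C3(C)OCCO3)c(OC)c2OC)COC1 | intermediate (key-step precursor)
17 | 6-lithio derivative of 16 (ligand-bound; configuration at the lithiated carbon set by the ligand) | C/C1=C/Oc2c(cc(C3(C)OCCO3)c(OC)c2OC)C([Li])OC1 | intermediate (not isolated)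
18 | lithium (2R,3R)-6,7-dimethoxy-5-(2-methyl-1,3-dioxolan-2-yl)-2-(prop-1-en-2-yl)-2,3-dihydro-1-benzofuran-3-olate | C=C(C)[C@H]1Oc2c(cc(C3(C)OCCO3)c(OC)c2OC)[C@H]1O[Li] | intermediate (not isolated)
19 | (2R,3R)-6,7-dimethoxy-5-(2-methyl-1,3-dioxolan-2-yl)-2-(prop-1-en-2-yl)-2,3-dihydro-1-benzofuran-3-ol (cis) | C=C(C)[C@H]1Oc2c(cc(C3(C)OCCO3)c(OC)c2OC)[C@H]1O | intermediate (key-step product)
20 | angelic acid, (2Z)-2-methylbut-2-enoic acid | C/C=C(/C)C(=O)O | starting material
21 | (2Z)-2-methylbut-2-enoic 2,4,6-trichlorobenzoic anhydride | C/C=C(/C)C(=O)OC(=O)c1c(Cl)cc(Cl)cc1Cl | intermediate (not isolated)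
22 | sodium (2R,3R)-6,7-dimethoxy-5-(2-methyl-1,3-dioxolan-2-yl)-2-(prop-1-en-2-yl)-2,3-dihydro-1-benzofuran-3-olate | C=C(C)[C@H]1Oc2c(cc(C3(C)OCCO3)c(OC)c2OC)[C@H]1O[Na] | intermediate (not isolated)
23 | (2R,3R)-6,7-dimethoxy-5-(2-methyl-1,3-dioxolan-2-yl)-2-(prop-1-en-2-yl)-2,3-dihydro-1-benzofuran-3-yl (2Z)-2-methylbut-2-enoate | C=C(C)[C@H]1Oc2c(cc(C3(C)OCCO3)c(OC)c2OC)[C@H]1OC(=O)/C(C)=C\C | intermediate
24 | (2R,3R)-5-acetyl-6,7-dimethoxy-2-(prop-1-en-2-yl)-2,3-dihydro-1-benzofuran-3-yl (2Z)-2-methylbut-2-enoate | C=C(C)[C@H]1Oc2c(cc(C(C)=O)c(OC)c2OC)[C@H]1OC(=O)/C(C)=C\C | target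

**Step count**

Total steps: 12. Longest linear sequence: 10 (steps 1, 2, 3, 6, 7, 8, 9, 10, 11, 12 from 2,3-dimethoxyphenol).

**Steps most likely to fail**

1. Step 10 (key step). What may go wrong: lithiation at a site other than the benzylic OCH2 (the enol-ether C2–H, the lone aryl C–H or the allylic OCH2), radical-pair [1,2] migration in place of the concerted shift, or weak discrimination by the ligand. The fallback uses known chemistry, sets out from 11 and comes back at 19; it makes the same C2–C3 bond by intramolecular carbonyl allylation. TBAF in THF removes the silyl group of 11 to give 2-{[(1Z)-3-hydroxy-2-methylprop-1-en-1-yl]oxy}-3,4-dimethoxy-5-(2-methyl-1,3-dioxolan-2-yl)benzaldehyde F1, and Ac2O/pyridine then gives (2Z)-3-[6-formyl-2,3-dimethoxy-4-(2-methyl-1,3-dioxolan-2-yl)phenoxy]-2-methylprop-2-en-1-yl acetate F2. Pd(PPh3)4 (cat.) with InI in THF (umpolung allylation through a π-allylpalladium and transmetalation to indium) turns F2 into a γ-aryloxyallylindium species, which adds through its oxygen-bearing carbon to the neighbouring aldehyde; the cyclic transition state is expected to favour the cis alcohol, obtained as the racemate, that is 19 together with (2S,3S)-6,7-dimethoxy-5-(2-methyl-1,3-dioxolan-2-yl)-2-(prop-1-en-2-yl)-2,3-dihydro-1-benzofuran-3-ol F3, and any trans isomer would be removed by chromatography. Lipase-catalysed acylation (Amano lipase PS, vinyl acetate, t-BuOMe) is expected, by the empirical rule for secondary benzylic alcohols, to convert the 3S enantiomer into (2S,3S)-6,7-dimethoxy-5-(2-methyl-1,3-dioxolan-2-yl)-2-(prop-1-en-2-yl)-2,3-dihydro-1-benzofuran-3-yl acetate F4 and to leave 19, which re-enters at step 11.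

2. Step 9. What may go wrong: intermolecular etherification to oligomers outrunning the eight-membered ring closure, or loss of the labile benzylic chloride by substitution with fluoride or adventitious hydroxide. The fallback sets out from 6 and comes back at 16; it builds the ring from two allylic SN2 reactions and then moves the alkene, and it also bypasses step 6, whose coupling of a hindered, chelating phenol carries a comparable risk. NaBH4 in MeOH reduces 6 to 6-(hydroxymethyl)-2,3-dimethoxy-4-(2-methyl-1,3-dioxolan-2-yl)phenol F5. Cs2CO3 and excess 3-chloro-2-(chloromethyl)prop-1-ene in MeCN alkylate only the phenol to give [2-{[2-(chloromethyl)prop-2-en-1-yl]oxy}-3,4-dimethoxy-5-(2-methyl-1,3-dioxolan-2-yl)phenyl]methanol F6, and NaH in DMF at high dilution closes the ring to 9,10-dimethoxy-3-methylidene-8-(2-methyl-1,3-dioxolan-2-yl)-3,4-dihydro-2H,6H-1,5-benzodioxocine F7. t-BuOK in DMSO at rt should then move the exocyclic alkene into the ring on the side of the more acidic aryloxy-methylene group to give 16; any regioisomeric enol ether is removed by chromatography.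

3. Step 11. What may go wrong: Z to E isomerisation of the angeloyl unit to the tiglate during acyl transfer, or slow acylation of the hindered hydroxyl cis to the isopropenyl group. The fallback sets out from 19 and comes back at 23; it builds the Z alkene on the ester instead of transferring it. 19 is esterified with 2-[bis(2,2,2-trifluoroethoxy)phosphoryl]propanoic acid (DCC, DMAP cat., CH2Cl2) to give (2R,3R)-6,7-dimethoxy-5-(2-methyl-1,3-dioxolan-2-yl)-2-(prop-1-en-2-yl)-2,3-dihydro-1-benzofuran-3-yl 2-[bis(2,2,2-trifluoroethoxy)phosphoryl]propanoate F8 (mixture of epimers at the phosphonate carbon), and Still–Gennari olefination (KN(SiMe3)2, 18-crown-6, THF, −78 °C, then acetaldehyde) should give the Z-trisubstituted enoate 23.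

**Further compounds**

F1 | step 10 | 2-{[(1Z)-3-hydroxy-2-methylprop-1-en-1-yl]oxy}-3,4-dimethoxy-5-(2-methyl-1,3-dioxolan-2-yl)benzaldehyde | CC1(OCCO1)c1cc(C=O)c(O/C=C(C)\CO)c(OC)c1OC
F2 | step 10 | (2Z)-3-[6-formyl-2,3-dimethoxy-4-(2-methyl-1,3-dioxolan-2-yl)phenoxy]-2-methylprop-2-en-1-yl acetate | CC1(OCCO1)c1cc(C=O)c(O/C=C(C)\COC(C)=O)c(OC)c1OC
F3 | step 10 | (2S,3S)-6,7-dimethoxy-5-(2-methyl-1,3-dioxolan-2-yl)-2-(prop-1-en-2-yl)-2,3-dihydro-1-benzofuran-3-ol (formed with 19 as the racemate) | C=C(C)[C@@H]1Oc2c(cc(C3(C)OCCO3)c(OC)c2OC)[C@@H]1O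
F4 | step 10 | (2S,3S)-6,7-dimethoxy-5-(2-methyl-1,3-dioxolan-2-yl)-2-(prop-1-en-2-yl)-2,3-dihydro-1-benzofuran-3-yl acetate | C=C(C)[C@@H]1Oc2c(cc(C3(C)OCCO3)c(OC)c2OC)[C@@H]1OC(C)=O
F5 | step 9 | 6-(hydroxymethyl)-2,3-dimethoxy-4-(2-methyl-1,3-dioxolan-2-yl)phenol | CC1(OCCO1)c1cc(CO)c(O)c(OC)c1OC
F6 | step 9 | [2-{[2-(chloromethyl)prop-2-en-1-yl]oxy}-3,4-dimethoxy-5-(2-methyl-1,3-dioxolan-2-yl)phenyl]methanol | CC1(OCCO1)c1cc(CO)c(OCC(=C)CCl)c(OC)c1OC
F7 | step 9 | 9,10-dimethoxy-3-methylidene-8-(2-methyl-1,3-dioxolan-2-yl)-3,4-dihydro-2H,6H-1,5-benzodioxocine | C=C1COCc2cc(C3(C)OCCO3)c(OC)c(OC)c2OC1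
F8 | step 11 | (2R,3R)-6,7-dimethoxy-5-(2-methyl-1,3-dioxolan-2-yl)-2-(prop-1-en-2-yl)-2,3-dihydro-1-benzofuran-3-yl 2-[bis(2,2,2-trifluoroethoxy)phosphoryl]propanoate | C=C(C)[C@H]1Oc2c(cc(C3(C)OCCO3)c(OC)c2OC)[C@H]1OC(=O)C(C)P(=O)(OCC(F)(F)F)OCC(F)(F)F
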